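**Retrosynthetic overview**

1. Numbering used throughout: C1 lactone C=O, C2 methylated quaternary bridgehead, C3 ketone, C4 the CHMe next to it, C5 the O–CH bridgehead, C6 the CHMe of the third bridge, C7 the spiro carbon, C8–C11 the oxane carbons (C9 bears OAc), C12 the methyl on C11. Enabling feature: the carbocycle C2–C3–C4–C5–C6–C7 of the 2-oxabicyclo[2.2.2]octane is a cyclohexanone whose two α-carbons are bonded to oxygen-bearing carbons (C4 to the lactone carbinol C5, C2 to the ketal-type spiro carbon C7 of the oxane). It is therefore a 3-oxopentanoate C2/C4 bis-nucleophile joined to a C5-aldehyde/C7-oxocarbenium bis-electrophile, and the C5 oxygen sits where it can close the lactone onto C1.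
2. Key disconnection: C4–C5 (aldol), O–C1 (lactone) and C2–C7 (ketal alkylation) are cut together. This removes the lactone bridge and the ketone bridge at once and leaves the acyclic β-keto imide 20 (C1–C4) and the monocyclic ketal aldehyde 16 (C5–C12).
3. Aldehyde 16: the oxane ring comes from ketalization of aldol adduct 9, made from Roche-ester ketone 8 (C5–C8) and aldehyde 4 (C9–C12) through the C8–C9 bond. C9 is corrected on the ring (oxidation, equatorial hydride delivery) and acetylated.
4. Stereochemistry: C11 and C6 are bought; C10 (alkylation) and C8 (aldol) are relayed from them; C9 comes from the ring. In the key step C4 and C5 are set by the C2 centre of 20 (itself erased afterwards), and C2 and C7 are relayed from C5, C6 and C8 during the bicyclization.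
5. Ring order: oxane (step 8), then δ-lactone and carbocycle together (step 16).

Key step: step 16

Remark on the chemistry: the C7 methyl ketals are drawn as the anomerically favoured axial-methoxy isomers; this centre is ionized in step 16, so its configuration is immaterial.

**Route**

Step 1
Reactants: 1 methyl (R)-3-hydroxybutanoate
Product: 2 methyl (2R,3R)-3-hydroxy-2-methylbutanoate
Conditions: LiN(i-Pr)2 (2.2 equiv), THF, −50 → −20 °C; MeI, −78 → −20 °C
Reagents that add atoms: iodomethane CI
Why: Fráter–Seebach alkylation: the chelated lithium alkoxide–enolate dianion is methylated on the face away from the C11 substituent, which should set C10 anti to the purchased C11 centre.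

Step 2
Reactants: 2 methyl (2R,3R)-3-hydroxy-2-methylbutanoate
Product: 3 methyl (2R,3R)-2-methyl-3-(triethylsilyloxy)butanoate
Conditions: Et3SiCl, imidazole, CH2Cl2, 0 °C
Reagents that add atoms: chlorotriethylsilane CC[Si](Cl)(CC)CC
Why: Silyl ether formation on the secondary alcohol; the triethylsilyl group is chosen because it should survive steps 3 and 7 and fall off in the acidic methanol of step 8.

Step 3
Reactants: 3 methyl (2R,3R)-2-methyl-3-(triethylsilyloxy)butanoate
Product: 4 (2R,3R)-2-methyl-3-(triethylsilyloxy)butanal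
Conditions: i-Bu2AlH, CH2Cl2, −78 °C
Reagents that add atoms: none
Why: Partial ester reduction with a dialkylaluminium hydride: the tetrahedral aluminium hemiacetal is stable at −78 °C and releases the aldehyde only on work-up, and the crude aldehyde is used at once so that C10 is not epimerized.

Step 4
Reactants: 5 methyl (S)-3-hydroxy-2-methylpropanoate (Roche ester)
Product: 6 methyl (S)-3-(benzyloxy)-2-methylpropanoate
Conditions: benzyl 2,2,2-trichloroacetimidate, TfOH (cat.), CH2Cl2–cyclohexane, rt
Reagents that add atoms: benzyl 2,2,2-trichloroacetimidate N=C(OCc1ccccc1)C(Cl)(Cl)Cl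
Why: Acid-catalysed O-benzylation with a trichloroacetimidate avoids the basic conditions that would epimerize or eliminate the β-hydroxy ester, so C6 is untouched.

Step 5
Reactants: 6 methyl (S)-3-(benzyloxy)-2-methylpropanoate
Product: 7 (S)-3-(benzyloxy)-N-methoxy-N,2-dimethylpropanamide
Conditions: MeNH(OMe)·HCl, i-PrMgCl, THF, −20 °C
Reagents that add atoms: N,O-dimethylhydroxylamine hydrochloride CNOC.Cl
Why: Weinreb amide formation by aminolysis of the ester with the magnesium amide of N,O-dimethylhydroxylamine, a process that does not enolize C6.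

Step 6
Reactants: 7 (S)-3-(benzyloxy)-N-methoxy-N,2-dimethylpropanamide
Product: 8 (S)-1-(benzyloxy)-2-methylpentan-3-one
Conditions: EtMgBr, THF, 0 °C
Reagents that add atoms: ethylmagnesium bromide CC[Mg]Br
Why: Weinreb ketone synthesis: the chelated tetrahedral magnesium adduct prevents a second addition and should give the ethyl ketone without touching C6.

Step 7
Reactants: 8 (S)-1-(benzyloxy)-2-methylpentan-3-one; 4 (2R,3R)-2-methyl-3-(triethylsilyloxy)butanal
Product: 9 (2S,4R,5S,6S,7R)-1-(benzyloxy)-5-hydroxy-2,4,6-trimethyl-7-(triethylsilyloxy)octan-3-one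
Conditions: TiCl4, i-Pr2NEt, CH2Cl2, −78 °C; then 4, −78 °C
Reagents that add atoms: none
Why: Chlorotitanium Z-enolate syn aldol through a closed Zimmerman–Traxler transition state: the C6 centre of the α-methyl-β-benzyloxy ketone should direct the new C8 methyl syn to the C6 methyl and the Z geometry makes C8/C9 syn, while the C9 carbinol configuration is of no consequence because step 9 erases it.

Step 8
Reactants: 9 (2S,4R,5S,6S,7R)-1-(benzyloxy)-5-hydroxy-2,4,6-trimethyl-7-(triethylsilyloxy)octan-3-one
Product: 11 (2S,3R,4S,5S,6R)-2-[(S)-1-(benzyloxy)propan-2-yl]-2-methoxy-3,5,6-trimethyloxan-4-ol, via hemiketal 10 (not isolated)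
Conditions: PPTS (cat.), MeOH, 0 °C → rt
Reagents that add atoms: methanol CO
Why: Acid-catalysed desilylation followed by ketalization: the freed C11 hydroxyl adds to the C7 ketone (6-exo-trig) to give hemiketal 10, and exchange with methanol should give the methyl ketal under anomeric control, with methoxy axial and the three ring methyls and the C7 side chain equatorial.

Step 9
Reactants: 11 (2S,3R,4S,5S,6R)-2-[(S)-1-(benzyloxy)propan-2-yl]-2-methoxy-3,5,6-trimethyloxan-4-ol
Product: 12 (2S,3R,5R,6R)-2-[(S)-1-(benzyloxy)propan-2-yl]-2-methoxy-3,5,6-trimethyloxan-4-one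
Conditions: Dess–Martin periodinane, pyridine, CH2Cl2, 0 °C
Reagents that add atoms: none
Why: Dess–Martin oxidation under pyridine buffering, kept neutral and cold so that the β,β-dialkoxy ketone does not lose methanol; C8 and C10 already carry equatorial methyls, the thermodynamic arrangement.

Step 10
Reactants: 12 (2S,3R,5R,6R)-2-[(S)-1-(benzyloxy)propan-2-yl]-2-methoxy-3,5,6-trimethyloxan-4-one
Product: 13 (2S,3R,4R,5S,6R)-2-[(S)-1-(benzyloxy)propan-2-yl]-2-methoxy-3,5,6-trimethyloxan-4-ol
Conditions: LiBH(s-Bu)3, THF, −78 °C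
Reagents that add atoms: none
Why: Diastereoselective ketone reduction with a bulky trialkylborohydride: approach along the equatorial trajectory, the axial face being closed by the axial C7 methoxy group, should deliver the axial C9 alcohol cis to both flanking methyls.

Step 11
Reactants: 13 (2S,3R,4R,5S,6R)-2-[(S)-1-(benzyloxy)propan-2-yl]-2-methoxy-3,5,6-trimethyloxan-4-ol
Product: 14 (2S,3R,4R,5R,6R)-2-[(S)-1-(benzyloxy)propan-2-yl]-2-methoxy-3,5,6-trimethyloxan-4-yl acetate
Conditions: Ac2O, Et3N, DMAP (cat.), CH2Cl2, rt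
Reagents that add atoms: acetic anhydride CC(=O)OC(C)=O
Why: DMAP-catalysed acyl transfer to the hindered axial alcohol; no stereocentre is touched.

Step 12
Reactants: 14 (2S,3R,4R,5R,6R)-2-[(S)-1-(benzyloxy)propan-2-yl]-2-methoxy-3,5,6-trimethyloxan-4-yl acetate
Product: 15 (2S,3R,4R,5R,6R)-2-[(S)-1-hydroxypropan-2-yl]-2-methoxy-3,5,6-trimethyloxan-4-yl acetate
Conditions: H2 (1 atm), Pd/C, EtOAc, rt
Reagents that add atoms: none
Why: Catalytic hydrogenolysis of the benzyl ether under neutral conditions that should leave the ketal and the acetate intact.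

Step 13
Reactants: 15 (2S,3R,4R,5R,6R)-2-[(S)-1-hydroxypropan-2-yl]-2-methoxy-3,5,6-trimethyloxan-4-yl acetate
Product: 16 (2R,3R,4R,5R,6R)-2-methoxy-3,5,6-trimethyl-2-[(S)-1-oxopropan-2-yl]oxan-4-yl acetate
Conditions: Dess–Martin periodinane, pyridine, CH2Cl2, 0 °C
Reagents that add atoms: none
Why: Dess–Martin oxidation of the primary alcohol under buffered, non-basic conditions should keep the α-centre C6 and the β-ketal intact; the aldehyde is used directly in step 16.

Step 14
Reactants: 17 (S)-4-benzyl-3-propanoyl-1,3-oxazolidin-2-one; 18 propanal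
Product: 19 (S)-4-benzyl-3-[(2S,3R)-3-hydroxy-2-methylpentanoyl]-1,3-oxazolidin-2-one
Conditions: Bu2BOTf, i-Pr2NEt, CH2Cl2, 0 °C; 18, −78 → 0 °C; then H2O2, MeOH, pH 7 buffer
Reagents that add atoms: none
Why: Evans syn aldol: the Z-dibutylboron enolate reacts through a Zimmerman–Traxler chair on the face opposite the benzyl group of the auxiliary, which should set both new centres (2S,3R).

Step 15
Reactants: 19 (S)-4-benzyl-3-[(2S,3R)-3-hydroxy-2-methylpentanoyl]-1,3-oxazolidin-2-one
Product: 20 (S)-4-benzyl-3-[(S)-2-methyl-3-oxopentanoyl]-1,3-oxazolidin-2-one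
Conditions: SO3·pyridine, DMSO, i-Pr2NEt, CH2Cl2, −10 °C
Reagents that add atoms: none
Why: Parikh–Doering oxidation to the β-keto imide; the C2 centre should not epimerize because allylic strain in the imide keeps the C2–H bond out of alignment with the carbonyl π systems.

Step 16
Reactants: 20 (S)-4-benzyl-3-[(S)-2-methyl-3-oxopentanoyl]-1,3-oxazolidin-2-one; 16 (2R,3R,4R,5R,6R)-2-methoxy-3,5,6-trimethyl-2-[(S)-1-oxopropan-2-yl]oxan-4-yl acetate
Product: 24 the target CNP0257416.1 (spiro oxane–2-oxabicyclo[2.2.2]octane-3,5-dione acetate; C2 S, C4 S, C5 R, C6 S, C7 S, C8 R, C9 R, C10 R, C11 R), via aldol adduct 21 (not isolated), via keto lactone 22 (not isolated), via oxocarbenium ion 23 (not isolated)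
Conditions: TiCl4, i-Pr2NEt, CH2Cl2, −5 °C (enolization of 20); 16, −78 °C; then i-Pr2NEt, −78 → 0 °C; then TiCl4, −78 → −20 °C
Reagents that add atoms: none
Why: Proposed new method: a titanium-mediated aldol/lactonization/ketal-alkylation cascade (a formal [3+3] bicycloannulation) in which the Z-chlorotitanium enolate of 20, formed only at C4 because allylic strain in the imide keeps C2–H unreactive, adds to aldehyde 16 to give aldolate 21, the C5 alkoxide then displaces the oxazolidinone from C1 to give keto lactone 22 as its titanium enolate, and fresh TiCl4 ionizes the C7 methyl ketal to oxocarbenium ion 23, which is captured by C2. The closest known reaction types are the titanium aldol of β-keto imides, the Lewis-acid alkylation of titanium enolates and 1,3-dicarbonyl compounds by ketals, and the formal [3+3] cyclization of 3-oxoalkanoate bis-nucleophiles with 1,3-bis-electrophiles. The lactone ring closes by 6-exo-trig acyl substitution at C1 and the carbocycle by a 6-(enolendo)-exo-trig attack of C2 on C7, which completes the 2-oxabicyclo[2.2.2]octane. C4 and C5 should be set in the chair Zimmerman–Traxler transition state under control of the C2 methyl centre of 20 (C2/C4 syn, C4/C5 syn), reinforced by the anti-Felkin preference of a Z-enolate for the α-methyl aldehyde (C5/C6 anti); C2 is then dictated by the bridge, and C7 by C6 and C8, because the C6–H bond must eclipse C7–C8 to keep the C6 and C8 methyl groups apart, which places the C5 arm and its enolate on the ring face opposite the axial C9 acetate. The step needs C4 to react before C2 and needs carbon rather than oxygen alkylation at C7: the first is secured by the imide, which unmasks C2 only after lactonization, and the second by the reversibility of mixed-ketal formation at C7 against the irreversible C–C bond.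

**Compound list**

1 | methyl (R)-3-hydroxybutanoate | C[C@@H](O)CC(=O)OC | starting material
2 | methyl (2R,3R)-3-hydroxy-2-methylbutanoate | C[C@@H](O)[C@@H](C)C(=O)OC | intermediate
3 | methyl (2R,3R)-2-methyl-3-(triethylsilyloxy)butanoate | C[C@@H](O[Si](CC)(CC)CC)[C@@H](C)C(=O)OC | intermediate
4 | (2R,3R)-2-methyl-3-(triethylsilyloxy)butanal | C[C@@H](O[Si](CC)(CC)CC)[C@@H](C)C=O | intermediate
5 | methyl (S)-3-hydroxy-2-methylpropanoate (Roche ester) | COC(=O)[C@@H](C)CO | starting material
6 | methyl (S)-3-(benzyloxy)-2-methylpropanoate | COC(=O)[C@@H](C)COCc1ccccc1 | intermediate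
7 | (S)-3-(benzyloxy)-N-methoxy-N,2-dimethylpropanamide | CON(C)C(=O)[C@@H](C)COCc1ccccc1 | intermediate
8 | (S)-1-(benzyloxy)-2-methylpentan-3-one | CCC(=O)[C@@H](C)COCc1ccccc1 | intermediate
9 | (2S,4R,5S,6S,7R)-1-(benzyloxy)-5-hydroxy-2,4,6-trimethyl-7-(triethylsilyloxy)octan-3-one (C6/C8 methyls syn, C8/C9 syn) | C[C@@H](O[Si](CC)(CC)CC)[C@@H](C)[C@H](O)[C@@H](C)C(=O)[C@@H](C)COCc1ccccc1 | intermediate
10 | hemiketal (2S,3R,4S,5S,6R)-2-[(S)-1-(benzyloxy)propan-2-yl]-3,5,6-trimethyloxane-2,4-diol | O[C@H]1[C@H](C)[C@@H](C)O[C@@]([C@@H](C)COCc2ccccc2)([C@@H]1C)O | intermediate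
11 | (2S,3R,4S,5S,6R)-2-[(S)-1-(benzyloxy)propan-2-yl]-2-methoxy-3,5,6-trimethyloxan-4-ol (C9 hydroxyl equatorial) | O[C@H]1[C@H](C)[C@@H](C)O[C@@]([C@@H](C)COCc2ccccc2)([C@@H]1C)OC | intermediate
12 | (2S,3R,5R,6R)-2-[(S)-1-(benzyloxy)propan-2-yl]-2-methoxy-3,5,6-trimethyloxan-4-one | O=C1[C@H](C)[C@@H](C)O[C@@]([C@@H](C)COCc2ccccc2)([C@@H]1C)OC | intermediate
13 | (2S,3R,4R,5S,6R)-2-[(S)-1-(benzyloxy)propan-2-yl]-2-methoxy-3,5,6-trimethyloxan-4-ol (C9 hydroxyl axial) | O[C@@H]1[C@H](C)[C@@H](C)O[C@@]([C@@H](C)COCc2ccccc2)([C@@H]1C)OC | intermediate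
14 | (2S,3R,4R,5R,6R)-2-[(S)-1-(benzyloxy)propan-2-yl]-2-methoxy-3,5,6-trimethyloxan-4-yl acetate | CC(=O)O[C@@H]1[C@H](C)[C@@H](C)O[C@@]([C@@H](C)COCc2ccccc2)([C@@H]1C)OC | intermediate
15 | (2S,3R,4R,5R,6R)-2-[(S)-1-hydroxypropan-2-yl]-2-methoxy-3,5,6-trimethyloxan-4-yl acetate | CC(=O)O[C@@H]1[C@H](C)[C@@H](C)O[C@@]([C@@H](C)CO)([C@@H]1C)OC | intermediate
16 | (2R,3R,4R,5R,6R)-2-methoxy-3,5,6-trimethyl-2-[(S)-1-oxopropan-2-yl]oxan-4-yl acetate | CC(=O)O[C@@H]1[C@H](C)[C@@H](C)O[C@@]([C@@H](C)C=O)([C@@H]1C)OC | intermediate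
17 | (S)-4-benzyl-3-propanoyl-1,3-oxazolidin-2-one | CCC(=O)N1[C@@H](Cc2ccccc2)COC1=O | starting material
18 | propanal | CCC=O | starting material
19 | (S)-4-benzyl-3-[(2S,3R)-3-hydroxy-2-methylpentanoyl]-1,3-oxazolidin-2-one | CC[C@@H](O)[C@H](C)C(=O)N1[C@@H](Cc2ccccc2)COC1=O | intermediate
20 | (S)-4-benzyl-3-[(S)-2-methyl-3-oxopentanoyl]-1,3-oxazolidin-2-one | CCC(=O)[C@H](C)C(=O)N1[C@@H](Cc2ccccc2)COC1=O | intermediate
21 | aldol adduct of 20 and 16, present as its titanium aldolate: (2S,3R,4R,5R,6R)-2-{(2S,3S,4S,6S)-7-[(S)-4-benzyl-2-oxo-1,3-oxazolidin-3-yl]-3-hydroxy-4,6-dimethyl-5,7-dioxoheptan-2-yl}-2-methoxy-3,5,6-trimethyloxan-4-yl acetate (C2/C4 syn, C4/C5 syn, C5/C6 anti) | CC(=O)O[C@@H]1[C@H](C)[C@@H](C)O[C@@]([C@@H](C)[C@@H](O)[C@H](C)C(=O)[C@H](C)C(=O)N2[C@@H](Cc3ccccc3)COC2=O)([C@@H]1C)OC | intermediate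
22 | keto lactone: the oxane of 16 carrying on C6 a 3,5-dimethyloxane-2,4-dione ring closed between the C5 oxygen and C1 (C4 and C5 as in 21, C2 enolizable) | CC(=O)O[C@@H]1[C@H](C)[C@@H](C)O[C@@]([C@@H](C)[C@H]2OC(=O)C(C)C(=O)[C@H]2C)([C@@H]1C)OC | intermediate
23 | oxocarbenium ion formed from 22 by loss of methoxide at C7 | CC(=O)O[C@@H]1[C@H](C)[C@@H](C)[O+]=C([C@@H](C)[C@H]2OC(=O)C(C)C(=O)[C@H]2C)[C@@H]1C | intermediate
24 | CNP0257416.1: 4-acetoxy-3,5,6-trimethyloxane spiro-fused at C7 to the 4,6,7-trimethyl-2-oxabicyclo[2.2.2]octane-3,5-dione (C2 S, C4 S, C5 R, C6 S, C7 S, C8 R, C9 R, C10 R, C11 R) | CC(=O)O[C@@H]1[C@H](C)[C@@H](C)O[C@@]2([C@@H]1C)[C@@H](C)[C@H]1OC(=O)[C@]2(C)C(=O)[C@H]1C | target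

**Step count and risks**

Total step count: 16. Longest linear sequence: 11 steps (steps 1–3, 7–13 and 16; equally steps 4–13 and 16).

Step 16 (proposed new method). What may go wrong: the titanium aldolate may not transfer the acyl group to close the lactone; the oxocarbenium ion may lose a proton from C6 and then expel the C5 carboxylate in a Ferrier-type elimination; the enolate may be alkylated on oxygen; or C2 may approach the axial face of C7. The fallback forms the same bonds in separate, known operations. It sets out from 16 and 20: only the titanium aldol is run and quenched at −78 °C, and aldol adduct 21 is isolated. Compound 21 is lactonized with i-Pr2NEt and catalytic DMAP in CH2Cl2 (intramolecular acyl transfer with release of the auxiliary) to give keto lactone 22. This is silylated (Me3SiCl, Et3N) to the trimethylsilyl enol ether F1. The carbocycle is then closed by a Me3SiOTf-catalysed intramolecular Mukaiyama-type addition of the enol silane to the ketal at −78 °C, which rejoins the route at 24.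

Step 9. What may go wrong: β-elimination of methanol from the β,β-dialkoxy ketone to the conjugated dihydropyranone, and epimerization at C8 or C10 through the enol. The fallback avoids the ketone altogether. It sets out from 11, whose equatorial C9 hydroxyl is inverted by Mitsunobu displacement (PPh3, diisopropyl azodicarboxylate, 4-nitrobenzoic acid, toluene) to the axial 4-nitrobenzoate F2. Methanolysis (K2CO3, MeOH) gives the axial alcohol and rejoins the route at 13, so steps 9 and 10 are not needed.

Step 7. What may go wrong: poor facial selectivity at C8, because the anti-Felkin preference of aldehyde 4 toward a Z-enolate opposes the control exerted by the ketone (mismatched double stereodifferentiation). The fallback uses the matched pairing instead. It sets out from 8 and 4: the E-enolate made with (c-Hex)2BCl and Et3N in Et2O gives, by an anti aldol in which the 1,4-induction of the ketone and the Felkin preference of 4 agree, the anti,anti aldol adduct F3 (the C8 epimer of 9). Ketalization as in step 8 gives the methyl ketal F4 and oxidation as in step 9 gives the ketone F5, which carries an axial C8 methyl. Equilibration through the enol with catalytic Et3N in CH2Cl2 moves this methyl to the equatorial position and rejoins the route at 12.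

Further compounds
F1 | step 16 | trimethylsilyl enol ether of keto lactone 22 (4-trimethylsilyloxy-5,6-dihydro-2H-pyran-2-one ring, all other centres as in 22) | CC(=O)O[C@@H]1[C@H](C)[C@@H](C)O[C@@]([C@@H](C)[C@H]2OC(=O)C(C)=C(O[Si](C)(C)C)[C@H]2C)([C@@H]1C)OC
F2 | step 9 | (2S,3R,4R,5R,6R)-2-[(S)-1-(benzyloxy)propan-2-yl]-2-methoxy-3,5,6-trimethyloxan-4-yl 4-nitrobenzoate (axial ester) | O=C(O[C@@H]1[C@H](C)[C@@H](C)O[C@@]([C@@H](C)COCc2ccccc2)([C@@H]1C)OC)c3ccc(cc3)[N+](=O)[O-]
F3 | step 7 | anti,anti aldol adduct, the C4 epimer of 9 in octanone numbering (C6/C8 methyls anti, C8/C9 anti) | C[C@@H](O[Si](CC)(CC)CC)[C@@H](C)[C@H](O)[C@H](C)C(=O)[C@@H](C)COCc1ccccc1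
F4 | step 7 | methyl ketal from F3, the C3 epimer of 11 in oxane numbering (axial C8 methyl) | O[C@H]1[C@H](C)[C@@H](C)O[C@@]([C@@H](C)COCc2ccccc2)([C@H]1C)OC
F5 | step 7 | ketone from F4, the C3 epimer of 12 in oxane numbering (axial C8 methyl) | O=C1[C@H](C)[C@@H](C)O[C@@]([C@@H](C)COCc2ccccc2)([C@H]1C)OC
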